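**Plan**

1. Lignan numbering is used: ring O1–C7–C8–C8'–C9'. C7 carries the guaiacyl ring, C8 the C9 hydroxymethyl, and C8' the exocyclic carbinol C7' with the catechol ring.
2. Enabling feature: C8 bears a CH2OH (the footprint of a terminal epoxide opened at its inner carbon), its ring neighbour C8' bears an exocyclic benzylic carbon (the footprint of an aryl alkyne), and O1–C9' between them is a propargylic ether. The ring can therefore be closed by making C8–C8' from a C8 radical.
3. Retrosynthesis: C7'–OH and H–C8' go back to a C8'=C7' benzylidene; C8–C8' is cut (radical 5-exo closure); the O1–C9' ether is cut to an epoxy alcohol and an aryl-propargyl bromide; C7–C8 is cut to O-benzylvanillin and CH2=CHMgBr; the aryl–alkyne bond is cut (Sonogashira).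
4. Forward: two fragments (2 and 3 steps) are joined as an ether, the only ring is closed with Cp2TiCl, the benzylidene is turned into the C7' carbinol by hydroboration, oxidation, epimerisation and reduction, and the protecting groups are removed.
5. Stereochemistry: C7 comes from a Sharpless kinetic-resolution epoxidation with D-(−)-DIPT; C8 from C7 in the radical ring closure (2,3-trans); C8' from base equilibration of the C7' ketone to the all-trans ring; C7' from Felkin–Anh hydride addition.

Key step: step 7

Assumption: the exocyclic alkene of 11 and 12 is expected as an E/Z mixture and is drawn without geometry, because both isomers converge on ketone 16.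

**Step 1**
Reactants: 1 4-(benzyloxy)-3-methoxybenzaldehyde (O-benzylvanillin); 2 vinylmagnesium bromide
Product: 3 rac-1-[4-(benzyloxy)-3-methoxyphenyl]prop-2-en-1-ol
Conditions: THF, 0 °C → rt; aq. NH4Cl
Reagents that add atoms: none
Why: Grignard 1,2-addition of the vinyl nucleophile to an unhindered aryl aldehyde should give the racemic allylic alcohol, the benzyl ether being inert.

**Step 2**
Reactants: 3 rac-1-[4-(benzyloxy)-3-methoxyphenyl]prop-2-en-1-ol
Product: 4 (R)-[4-(benzyloxy)-3-methoxyphenyl][(2S)-oxiran-2-yl]methanol (erythro)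
Conditions: Ti(OiPr)4 (0.1 equiv), D-(−)-diisopropyl tartrate (0.15 equiv), t-BuOOH (0.45 equiv, anhydrous), powdered 4 Å MS, CH2Cl2, −20 °C; cold aq. NaOH/brine work-up; unreacted (R)-3 removed by chromatography
Reagents that add atoms: tert-butyl hydroperoxide, CC(C)(C)OO
Why: Sharpless kinetic resolution: with D-(−)-DIPT the titanium tartrate catalyst should epoxidise the (S)-alcohol far faster than the (R)-alcohol and on the face that gives the erythro epoxy alcohol, so stopping below half conversion should deliver 4 with the C7 configuration of the target (the oxirane centre is set as S but is erased in step 7).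

**Step 3**
Reactants: 5 4-bromobenzene-1,2-diol
Product: 6 1,2-bis(benzyloxy)-4-bromobenzene
Conditions: BnBr (2.2 equiv), K2CO3, DMF, 60 °C
Reagents that add atoms: benzyl bromide, BrCc1ccccc1
Why: Williamson ether synthesis on both phenols; the aryl bromide is inert to carbonate and benzyl bromide.

**Step 4**
Reactants: 6 1,2-bis(benzyloxy)-4-bromobenzene; 7 prop-2-yn-1-ol
Product: 8 3-[3,4-bis(benzyloxy)phenyl]prop-2-yn-1-ol
Conditions: Pd(PPh3)2Cl2 (3 mol %), CuI (5 mol %), Et3N, 80 °C
Reagents that add atoms: none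
Why: Sonogashira coupling: zerovalent palladium formed in situ inserts into the aryl C–Br bond and the copper acetylide of 7 transmetalates, the electron-rich bromide needing heat but nothing else in 6 being reactive.

**Step 5**
Reactants: 8 3-[3,4-bis(benzyloxy)phenyl]prop-2-yn-1-ol
Product: 9 1,2-bis(benzyloxy)-4-(3-bromoprop-1-yn-1-yl)benzene
Conditions: CBr4, PPh3, CH2Cl2, 0 °C
Reagents that add atoms: carbon tetrabromide, BrC(Br)(Br)Br
Why: Appel bromination: the alkoxyphosphonium ion of the primary propargylic alcohol is displaced by bromide under neutral conditions that spare the benzyl ethers and the alkyne.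

**Step 6**
Reactants: 4 (R)-[4-(benzyloxy)-3-methoxyphenyl][(2S)-oxiran-2-yl]methanol; 9 1,2-bis(benzyloxy)-4-(3-bromoprop-1-yn-1-yl)benzene
Product: 10 (2S)-2-{(R)-[4-(benzyloxy)-3-methoxyphenyl]({3-[3,4-bis(benzyloxy)phenyl]prop-2-yn-1-yl}oxy)methyl}oxirane
Conditions: Ag2O (2 equiv), 9 (1.5 equiv), powdered 4 Å MS, CH2Cl2, rt, dark
Reagents that add atoms: none
Why: Silver-oxide-promoted Williamson-type etherification: Ag2O activates the propargylic bromide as a halophile without generating a free alkoxide, which should avoid Payne rearrangement and opening of the neighbouring oxirane, and no stereocentre is touched.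

**Step 7**
Reactants: 10 (2S)-2-{(R)-[4-(benzyloxy)-3-methoxyphenyl]({3-[3,4-bis(benzyloxy)phenyl]prop-2-yn-1-yl}oxy)methyl}oxirane
Product: 11 {(2S,3R)-2-[4-(benzyloxy)-3-methoxyphenyl]-4-[3,4-bis(benzyloxy)benzylidene]tetrahydrofuran-3-yl}methanol (alkene geometry unassigned)
Conditions: Cp2TiCl2 (2.5 equiv), Zn dust, THF, rt (gives green Cp2TiCl); added dropwise to 10 in THF, rt; then 1 M HCl, 0 °C
Reagents that add atoms: none
Why: Cp2TiCl (trivalent titanium, from Cp2TiCl2 and Zn) binds the oxirane oxygen and transfers one electron, breaking the C8–O bond to give the secondary C8 radical while O9 stays on tetravalent titanium; this is the Nugent–RajanBabu reductive epoxide opening, and the closest known reaction type is its use in radical cyclisations of epoxy propargyl ethers to 4-alkylidene tetrahydrofurans. The C8 radical adds to the near alkyne carbon C8' in a 5-exo-dig closure that forms C8–C8' and ring O1–C7–C8–C8'–C9', and the aryl-stabilised vinyl radical at C7' is quenched by hydrogen abstraction from THF or by a second Cp2TiCl followed by protonation in the acid work-up. The one new stereocentre, C8, is controlled by C7: in the chair-like transition state the C7 aryl group lies pseudo-equatorial, so aryl and CH2O[Ti] should end up trans on the ring, and the oxirane configuration of 10 has no influence because C8 becomes a planar radical. The step needs opening toward the inner carbon, which the greater stability of the secondary over the primary radical secures, and it needs cyclisation to outrun capture of the C8 radical by a second titanium (which would deoxygenate the substrate to the allyl ether); the conjugated aryl alkyne held three atoms away is a fast acceptor and slow addition keeps the titanium concentration low. Benzyl ethers, the benzylic C7–O bond and the arenes are inert to the reagent, and the alkene geometry formed is of no consequence.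

**Step 8**
Reactants: 11 {(2S,3R)-2-[4-(benzyloxy)-3-methoxyphenyl]-4-[3,4-bis(benzyloxy)benzylidene]tetrahydrofuran-3-yl}methanol
Product: 12 tert-butyl({(2S,3R)-2-[4-(benzyloxy)-3-methoxyphenyl]-4-[3,4-bis(benzyloxy)benzylidene]tetrahydrofuran-3-yl}methoxy)dimethylsilane
Conditions: TBSCl, imidazole, DMF, rt
Reagents that add atoms: tert-butyldimethylsilyl chloride, CC(C)(C)[Si](C)(C)Cl
Why: Silyl ether formation on the primary alcohol keeps C9 from being oxidised in step 10 and stops O9 from closing a hemiketal onto the C7' ketone, which would lock the unwanted 8,8'-cis arrangement.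

**Step 9**
Reactants: 12 tert-butyl({(2S,3R)-2-[4-(benzyloxy)-3-methoxyphenyl]-4-[3,4-bis(benzyloxy)benzylidene]tetrahydrofuran-3-yl}methoxy)dimethylsilane
Product: 14 [3,4-bis(benzyloxy)phenyl][(3R,4R,5S)-5-[4-(benzyloxy)-3-methoxyphenyl]-4-({[tert-butyl(dimethyl)silyl]oxy}methyl)tetrahydrofuran-3-yl]methanol (8,8'-cis; carbinol carbon as an epimer mixture), via alkylborane 13 (not isolated)
Conditions: BH3·THF, THF, 0 °C → rt; then 3 M NaOH, 30% H2O2, 0 °C → rt
Reagents that add atoms: hydrogen peroxide, OO
Why: Brown hydroboration–oxidation: boron should add to the less substituted, benzylic carbon C7' and hydrogen to C8' from the ring face opposite the C8 CH2OTBS group, and oxidation of the C–B bond with retention puts the hydroxyl on C7'; the 8,8'-cis alcohol expected here is provisional, since both new centres are reset in steps 10–12.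

**Step 10**
Reactants: 14 [3,4-bis(benzyloxy)phenyl][(3R,4R,5S)-5-[4-(benzyloxy)-3-methoxyphenyl]-4-({[tert-butyl(dimethyl)silyl]oxy}methyl)tetrahydrofuran-3-yl]methanol (8,8'-cis)
Product: 15 [3,4-bis(benzyloxy)phenyl][(3R,4R,5S)-5-[4-(benzyloxy)-3-methoxyphenyl]-4-({[tert-butyl(dimethyl)silyl]oxy}methyl)tetrahydrofuran-3-yl]methanone (8,8'-cis)
Conditions: Dess–Martin periodinane, NaHCO3, CH2Cl2, rt
Reagents that add atoms: none
Why: Dess–Martin oxidation of a secondary benzylic alcohol to the aryl ketone under buffered, non-acidic conditions merges the C7' epimers into one compound and leaves the silyl and benzyl ethers intact.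

**Step 11**
Reactants: 15 [3,4-bis(benzyloxy)phenyl][(3R,4R,5S)-5-[4-(benzyloxy)-3-methoxyphenyl]-4-({[tert-butyl(dimethyl)silyl]oxy}methyl)tetrahydrofuran-3-yl]methanone (8,8'-cis)
Product: 16 [3,4-bis(benzyloxy)phenyl][(3S,4R,5S)-5-[4-(benzyloxy)-3-methoxyphenyl]-4-({[tert-butyl(dimethyl)silyl]oxy}methyl)tetrahydrofuran-3-yl]methanone (all-trans)
Conditions: DBU (1 equiv), toluene, 60 °C; residual cis ketone separated and resubmitted
Reagents that add atoms: none
Why: Base-mediated epimerisation through the enolate: C8' is the only acidic stereocentre, and the 3,4-trans arrangement that relieves the clash of the aroyl and CH2OTBS groups should dominate at equilibrium, any ring-opened enone from β-elimination of O1 reclosing to the same mixture.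

**Step 12**
Reactants: 16 [3,4-bis(benzyloxy)phenyl][(3S,4R,5S)-5-[4-(benzyloxy)-3-methoxyphenyl]-4-({[tert-butyl(dimethyl)silyl]oxy}methyl)tetrahydrofuran-3-yl]methanone (all-trans)
Product: 17 (R)-[3,4-bis(benzyloxy)phenyl][(3S,4R,5S)-5-[4-(benzyloxy)-3-methoxyphenyl]-4-({[tert-butyl(dimethyl)silyl]oxy}methyl)tetrahydrofuran-3-yl]methanol
Conditions: LiBH(s-Bu)3, THF, −78 °C; aq. NH4Cl
Reagents that add atoms: none
Why: Felkin–Anh-controlled ketone reduction: with the branched ring carbon C8 as the large group anti to the incoming hydride and H8' beside its trajectory, the bulky borohydride should attack the face that gives the (7'R) alcohol, which is also the face a Li–O1 chelate would leave open.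

**Step 13**
Reactants: 17 (R)-[3,4-bis(benzyloxy)phenyl][(3S,4R,5S)-5-[4-(benzyloxy)-3-methoxyphenyl]-4-({[tert-butyl(dimethyl)silyl]oxy}methyl)tetrahydrofuran-3-yl]methanol
Product: 18 (R)-[3,4-bis(benzyloxy)phenyl][(3S,4R,5S)-5-[4-(benzyloxy)-3-methoxyphenyl]-4-(hydroxymethyl)tetrahydrofuran-3-yl]methanol
Conditions: Bu4NF, THF, 0 °C → rt
Reagents that add atoms: none
Why: Fluoride-mediated desilylation frees the primary alcohol without affecting the benzyl ethers or the benzylic alcohol.

**Step 14**
Reactants: 18 (R)-[3,4-bis(benzyloxy)phenyl][(3S,4R,5S)-5-[4-(benzyloxy)-3-methoxyphenyl]-4-(hydroxymethyl)tetrahydrofuran-3-yl]methanol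
Product: 19 4-[(R)-hydroxy{(3S,4R,5S)-4-(hydroxymethyl)-5-(4-hydroxy-3-methoxyphenyl)tetrahydrofuran-3-yl}methyl]benzene-1,2-diol (CNP0197133.1; 7S,8R,7'R,8'S)
Conditions: H2 (1 atm), 10% Pd/C, EtOAc–THF, rt; stopped when uptake ends
Reagents that add atoms: none
Why: Catalytic hydrogenolysis of the three aryl benzyl ethers is fast at 1 atm in a neutral, non-nucleophilic solvent, so it should finish before the benzylic C7–O1 and C7'–OH bonds are attacked and without solvent exchange at C7'.

**Compound list**

1 | 4-(benzyloxy)-3-methoxybenzaldehyde | COc1cc(C=O)ccc1OCc1ccccc1 | starting material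
2 | vinylmagnesium bromide | C=C[Mg]Br | starting material
3 | rac-1-[4-(benzyloxy)-3-methoxyphenyl]prop-2-en-1-ol | COc1cc(C(O)C=C)ccc1OCc1ccccc1 | intermediate
4 | (R)-[4-(benzyloxy)-3-methoxyphenyl][(2S)-oxiran-2-yl]methanol | COc1cc([C@@H](O)[C@@H]2CO2)ccc1OCc1ccccc1 | intermediate
5 | 4-bromobenzene-1,2-diol | Oc1ccc(Br)cc1O | starting material
6 | 1,2-bis(benzyloxy)-4-bromobenzene | Brc1ccc(OCc2ccccc2)c(OCc2ccccc2)c1 | intermediate
7 | prop-2-yn-1-ol | C#CCO | starting material
8 | 3-[3,4-bis(benzyloxy)phenyl]prop-2-yn-1-ol | OCC#Cc1ccc(OCc2ccccc2)c(OCc2ccccc2)c1 | intermediate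
9 | 1,2-bis(benzyloxy)-4-(3-bromoprop-1-yn-1-yl)benzene | BrCC#Cc1ccc(OCc2ccccc2)c(OCc2ccccc2)c1 | intermediate
10 | (2S)-2-{(R)-[4-(benzyloxy)-3-methoxyphenyl]({3-[3,4-bis(benzyloxy)phenyl]prop-2-yn-1-yl}oxy)methyl}oxirane | COc1cc([C@@H](OCC#Cc2ccc(OCc3ccccc3)c(OCc3ccccc3)c2)[C@@H]2CO2)ccc1OCc1ccccc1 | intermediate
11 | {(2S,3R)-2-[4-(benzyloxy)-3-methoxyphenyl]-4-[3,4-bis(benzyloxy)benzylidene]tetrahydrofuran-3-yl}methanol, alkene geometry unassigned | COc1cc([C@H]2OCC(=Cc3ccc(OCc4ccccc4)c(OCc4ccccc4)c3)[C@@H]2CO)ccc1OCc1ccccc1 | intermediate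
12 | tert-butyl({(2S,3R)-2-[4-(benzyloxy)-3-methoxyphenyl]-4-[3,4-bis(benzyloxy)benzylidene]tetrahydrofuran-3-yl}methoxy)dimethylsilane | COc1cc([C@H]2OCC(=Cc3ccc(OCc4ccccc4)c(OCc4ccccc4)c3)[C@@H]2CO[Si](C)(C)C(C)(C)C)ccc1OCc1ccccc1 | intermediate
13 | C7' alkylborane of 12 (BH2 on the benzylic carbon, 8,8'-cis), not isolated | COc1cc([C@H]2OC[C@H](C(B)c3ccc(OCc4ccccc4)c(OCc4ccccc4)c3)[C@@H]2CO[Si](C)(C)C(C)(C)C)ccc1OCc1ccccc1 | intermediate
14 | [3,4-bis(benzyloxy)phenyl][(3R,4R,5S)-5-[4-(benzyloxy)-3-methoxyphenyl]-4-({[tert-butyl(dimethyl)silyl]oxy}methyl)tetrahydrofuran-3-yl]methanol, carbinol epimers | COc1cc([C@H]2OC[C@H](C(O)c3ccc(OCc4ccccc4)c(OCc4ccccc4)c3)[C@@H]2CO[Si](C)(C)C(C)(C)C)ccc1OCc1ccccc1 | intermediate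
15 | [3,4-bis(benzyloxy)phenyl][(3R,4R,5S)-5-[4-(benzyloxy)-3-methoxyphenyl]-4-({[tert-butyl(dimethyl)silyl]oxy}methyl)tetrahydrofuran-3-yl]methanone | COc1cc([C@H]2OC[C@H](C(=O)c3ccc(OCc4ccccc4)c(OCc4ccccc4)c3)[C@@H]2CO[Si](C)(C)C(C)(C)C)ccc1OCc1ccccc1 | intermediate
16 | [3,4-bis(benzyloxy)phenyl][(3S,4R,5S)-5-[4-(benzyloxy)-3-methoxyphenyl]-4-({[tert-butyl(dimethyl)silyl]oxy}methyl)tetrahydrofuran-3-yl]methanone | COc1cc([C@H]2OC[C@@H](C(=O)c3ccc(OCc4ccccc4)c(OCc4ccccc4)c3)[C@@H]2CO[Si](C)(C)C(C)(C)C)ccc1OCc1ccccc1 | intermediate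
17 | (R)-[3,4-bis(benzyloxy)phenyl][(3S,4R,5S)-5-[4-(benzyloxy)-3-methoxyphenyl]-4-({[tert-butyl(dimethyl)silyl]oxy}methyl)tetrahydrofuran-3-yl]methanol | COc1cc([C@H]2OC[C@@H]([C@@H](O)c3ccc(OCc4ccccc4)c(OCc4ccccc4)c3)[C@@H]2CO[Si](C)(C)C(C)(C)C)ccc1OCc1ccccc1 | intermediate
18 | (R)-[3,4-bis(benzyloxy)phenyl][(3S,4R,5S)-5-[4-(benzyloxy)-3-methoxyphenyl]-4-(hydroxymethyl)tetrahydrofuran-3-yl]methanol | COc1cc([C@H]2OC[C@@H]([C@@H](O)c3ccc(OCc4ccccc4)c(OCc4ccccc4)c3)[C@@H]2CO)ccc1OCc1ccccc1 | intermediate
19 | 4-[(R)-hydroxy{(3S,4R,5S)-4-(hydroxymethyl)-5-(4-hydroxy-3-methoxyphenyl)tetrahydrofuran-3-yl}methyl]benzene-1,2-diol | COc1cc([C@H]2OC[C@@H]([C@@H](O)c3ccc(O)c(O)c3)[C@@H]2CO)ccc1O | target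

**Totals**

Total steps: 14. Longest linear sequence: 12 steps (steps 3–14, from 4-bromobenzene-1,2-diol 5 through bromide 9 to the target). Steps 1 and 2 form the two-step side branch that supplies epoxy alcohol 4 to step 6.

**Steps most likely to fail**

1. Step 6 (ether union). What may go wrong: slow O-alkylation of the hindered benzylic hydroxyl by the ionisable aryl-propargyl bromide, with silver-assisted ionisation leading to allenyl ether or silver-promoted opening of the oxirane. The fallback sets out from 4 and returns at 10, joining the fragments in two stages instead of one. Compound 4 is alkylated with parent propargyl bromide, a small electrophile that can be used in large excess (Ag2O, 4 Å MS, Et2O, rt), to give (2S)-2-{(R)-[4-(benzyloxy)-3-methoxyphenyl](prop-2-yn-1-yloxy)methyl}oxirane F1. The aryl group is then attached by a copper-free Sonogashira coupling of F1 with aryl bromide 6 (PdCl2(MeCN)2, XPhos, Cs2CO3, MeCN, 70 °C), which gives 10; steps 4 and 5 are then not needed.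

2. Step 12 (C7' reduction). What may go wrong: poor facial selectivity, because the two ring branches on C8' that steer the hydride differ only moderately in size. The fallback sets out from 16 and returns at 17, replacing substrate control by reagent control. Corey–Bakshi–Shibata reduction with 2-methyl-CBS-oxazaborolidine (enantiomer chosen for the C7' configuration of 17) and BH3·SMe2 (THF, −20 °C) treats the aryl group as the large substituent and should deliver the (R)-carbinol, reinforcing the Felkin–Anh preference. No new compound is involved.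

3. Step 2 (kinetic-resolution epoxidation). What may go wrong: insufficient enantiomeric purity of a product taken from a kinetic resolution, and titanium-promoted opening of the electron-rich benzylic epoxy alcohol. The fallback sets out from 3 and returns at 11; it resolves by destroying the unwanted enantiomer and introduces the oxirane only after the ether bond is made. Racemic 3 is epoxidised with the L-(+)-DIPT catalyst (Ti(OiPr)4, t-BuOOH, 4 Å MS, CH2Cl2, −20 °C) to about 60% conversion, which consumes the (R)-alcohol as (S)-[4-(benzyloxy)-3-methoxyphenyl][(2R)-oxiran-2-yl]methanol F3 (discarded) and leaves (S)-1-[4-(benzyloxy)-3-methoxyphenyl]prop-2-en-1-ol F2. Williamson etherification of F2 with bromide 9 (NaH, THF–DMF, 0 °C) gives 1-(benzyloxy)-4-[(1S)-1-({3-[3,4-bis(benzyloxy)phenyl]prop-2-yn-1-yl}oxy)prop-2-en-1-yl]-2-methoxybenzene F4. Epoxidation of the terminal alkene of F4 (mCPBA, NaHCO3, CH2Cl2, rt) gives 10 together with its oxirane epimer (2R)-2-{(R)-[4-(benzyloxy)-3-methoxyphenyl]({3-[3,4-bis(benzyloxy)phenyl]prop-2-yn-1-yl}oxy)methyl}oxirane F5. The mixture is cyclised under the conditions of step 7, both epimers passing through the same C8 radical, to give 11.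

**Further compounds**

F1 | step 6 | (2S)-2-{(R)-[4-(benzyloxy)-3-methoxyphenyl](prop-2-yn-1-yloxy)methyl}oxirane | COc1cc([C@@H](OCC#C)[C@@H]2CO2)ccc1OCc1ccccc1
F0 | step 12 | none | none
F2 | step 2 | (S)-1-[4-(benzyloxy)-3-methoxyphenyl]prop-2-en-1-ol | COc1cc([C@@H](O)C=C)ccc1OCc1ccccc1
F3 | step 2 | (S)-[4-(benzyloxy)-3-methoxyphenyl][(2R)-oxiran-2-yl]methanol | COc1cc([C@H](O)[C@H]2CO2)ccc1OCc1ccccc1
F4 | step 2 | 1-(benzyloxy)-4-[(1S)-1-({3-[3,4-bis(benzyloxy)phenyl]prop-2-yn-1-yl}oxy)prop-2-en-1-yl]-2-methoxybenzene | COc1cc([C@@H](OCC#Cc2ccc(OCc3ccccc3)c(OCc3ccccc3)c2)C=C)ccc1OCc1ccccc1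
F5 | step 2 | (2R)-2-{(R)-[4-(benzyloxy)-3-methoxyphenyl]({3-[3,4-bis(benzyloxy)phenyl]prop-2-yn-1-yl}oxy)methyl}oxirane | COc1cc([C@@H](OCC#Cc2ccc(OCc3ccccc3)c(OCc3ccccc3)c2)[C@H]2CO2)ccc1OCc1ccccc1
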